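Left-handed product and right-handed product have the same energy, so their interconversion pulls any mixture of them towards equal amounts. The single-handed catalyst can prefer one product, but the end point of that interconversion is still equal amounts. When you repeat these runs, the thing to watch is how much of its preference survives until you sample.

all flasks: left-handed substrate 0.30 M; partner 0.360 M; free catalyst 0.23 mM; impurity 31 µM; added ligand 0.84 mM; right-handed substrate 0.30 M; time 2.0 h

| run | temperature |
|---|---|
| Sunday's | 110 °C |
| Tuesday's | 150 °C |
| Wednesday's | 130 °C |

    free catalyst + right-handed substrate ⇌ catalyst intermediate B (K1 = 11 M⁻¹, k1 = 38000 M⁻¹ min⁻¹, Ea1 = 42.0 kJ mol⁻¹, ΔH1 = 37.0 kJ mol⁻¹)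
    partner + catalyst intermediate A → free catalyst + left-handed product (k2 = 86 M⁻¹ min⁻¹, Ea2 = 58.0 kJ mol⁻¹)
    free catalyst + added ligand ⇌ idle complex, settled at all times (K3 = 660 M⁻¹, ΔH3 = −7.00 kJ mol⁻¹)
    free catalyst + impurity → spent catalyst (k4 = 14000 M⁻¹ min⁻¹, Ea4 = 51.0 kJ mol⁻¹)
    free catalyst + left-handed substrate ⇌ catalyst intermediate A (K5 = 2.6 M⁻¹, k5 = 1000 M⁻¹ min⁻¹, Ea5 = 62.0 kJ mol⁻¹, ΔH5 = −8.00 kJ mol⁻¹)
    partner + catalyst intermediate B → free catalyst + right-handed product (k6 = 40 M⁻¹ min⁻¹, Ea6 = 80.0 kJ mol⁻¹)
    left-handed product ⇌ right-handed product (k7 = 0.030 min⁻¹, Ea7 = 110 kJ mol⁻¹)
    (constants at 110 °C)

- free catalyst is single-handed; left-handed substrate and right-handed substrate are mirror images of each other, charged as a racemate, each of them at the stated concentration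
- constants are those at 110 °C; use the activation energies and enthalpies for any other temperature

1. the flask with the highest share of left-handed product in all that became left-handed product or right-handed product ("all alike" if they lie within 1.5 percentage points) (Sunday's / Tuesday's / Wednesday's / all alike)
2. share of left-handed product in all that became left-handed product or right-handed product, Sunday's
3. share of left-handed product in all that became left-handed product or right-handed product, Tuesday's
4. share of left-handed product in all that became left-handed product or right-handed product, Wednesday's

Start with the preference, on Sunday's. Catalyst intermediate A comes undone at 385 min⁻¹, faster than the partner takes it at 31.0 min⁻¹. Catalyst intermediate B comes undone at 3450 min⁻¹, faster than the partner takes it at 14.4 min⁻¹. So I treat both intermediates as balanced with their substrates. The selectivity factor, left-handed over right-handed formation, is then 0.508. That gives a left-handed share of 33.7%.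

But the products do not stay as made. On Sunday's their mixture relaxes with a half-life of 11.6 min, shorter than the 2.0 h run. On Tuesday's the half-life is 0.442 min, shorter still.

So turn that time into a number. If formation runs steadily, the excess of one product settles while the total keeps growing. The fraction of the made excess still standing at the reading is the memory, one over twice the interconversion constant times the run time: 0.139 on Sunday's, 0.00531 on Tuesday's. The left-handed share is then 0.5 × (1 − formation excess × memory).

Sunday's formation excess at the charged amounts is 0.326, so this first estimate of its share is 47.7%. That lies 2.3 percentage points below even, beyond the margin, so on this estimate the flasks differ.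

The objection is that formation is not steady. The right-handed substrate is used faster, so the imbalance fades. I reckon the fade for Sunday's. The partner is the limiting reagent. I take the impurity's amount off the catalyst and share the rest among its forms at the start. The partner then falls at about 0.00703 min⁻¹, which makes 0.205 M of product. Those losses move the late formation ratio to 0.716, an excess of 0.166. Sunday's share becomes 48.8%, which is 1.2 points below even, inside the margin.

By this rule Tuesday's share stays above 49.7%, even at a full formation excess. Wednesday's runs hotter than Sunday's and cooler than Tuesday's, so its memory lies between theirs. I commit to all alike, though not by much.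

The forecast says all alike, with Sunday's 48.8%, Tuesday's 50% and Wednesday's 49.96%. Its ground: the excess “tracks the current formation imbalance”. Where the forecast gives Tuesday's a value, I give only a bound.

The simulation gives all alike: Sunday's 48.9%, Tuesday's 50.0%, Wednesday's 50.0%. At the end of Sunday's, 58% of the right-handed substrate stands against 77% of the left-handed. Read back through the share rule with the memory of 0.139, Sunday's share gives a formation excess of 0.161, against my 0.166. Now take the neighbour of Tuesday's with 0.90 M of partner. Its temperature and time are Tuesday's, so its memory stays 0.00531 and its share should stand within 0.27 points of even. The computed share is 50.0%.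

The numbers of this flask are invented; what happens was integrated by code.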